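## The problem

Luteolin 3'-sulfate (20) is a flat, achiral 2-arylchromen-4-one. Ring A is a phloroglucinol-type benzo ring with hydroxyls at C5 and C7, ring C is the 4-pyranone, and ring B is a catechol joined through C1' to C2. There is no stereocentre, so the whole selectivity problem is positional. Of four phenolic oxygens only O3' carries the sulfate, and O3' and O4' sit on neighbouring carbons of ring B with almost the same acidity, so sulfation of luteolin itself cannot be expected to choose between them. The aryl sulfate monoester is the fragile group: it is lost in acid and is awkward to purify. It must therefore be introduced late, on the only free hydroxyl, and the other three oxygens must be unmasked under neutral conditions, which points to benzyl ethers and hydrogenolysis. The chromone tolerates mild acid but is opened by hot hydroxide, and the 5-benzyl ether peri to the carbonyl is the ether most easily lost in strong acid. The feature that allows an unusual solution lies in ring B. C2' and C3' with O3' are the two carbons of an ynol ether. C1', C6', C5' and C4' with O4' are C6, C5, C4 and C3 of a 3-alkoxy-2-pyrone bound through C6 to chromone C2. The O1–C2 unit of that pyrone can leave as CO2, so forming C1'–C2' and C3'–C4' gives ring B in the aromatic state, with its two oxygens coming from different partners under different protecting groups.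

## Retrosynthesis

**20 from 19.** The three benzyl C–O bonds at O5, O7 and O4' are cut last. Hydrogenolysis is neutral and leaves the S–O ester alone, whereas acid-labile ethers would endanger the sulfate. The sulfate 19 is no simpler in skeleton, but it is organic-soluble and fully differentiated. The forward step must spare the sulfate and the C2–C3 double bond.

**19 from 18, and 18 from 17.** The S–O3' bond is cut, then the Si–O3' bond. In phenol 18 the hydroxyl to be sulfated is the only free one, so sulfation needs no selectivity. The silyl ether in 17 is orthogonal to the benzyl ethers, so fluoride can free O3' alone.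

**17 from 10 and 15.** Ring B is cut at C1'–C2' and C3'–C4'. The neighbouring cuts (C2–C1', or building ring C onto a preformed benzoyl unit) would require a catechol that is already differentiated. This cut creates the differentiation: O4' comes as the benzyloxy group of pyronylchromone 10, and O3' comes as the silyloxy group of ynol ether 15. The precursors are far simpler than 17: an aromatic ring is replaced by a sugar-derived lactone and a two-carbon alkyne. The forward reaction has to be an inverse-demand cycloaddition with one defined orientation, followed by loss of CO2 from the bridged lactone 16.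

**10 from 9, and 9 from 5 and 7.** Ring C is opened at O1–C2 (cyclodehydration of the o-hydroxyaryl β-diketone 9). The diketone is then cut between chromone C3 and C2, that is, between the acetyl methyl carbon of acetophenone 7 and the carboxyl carbon of pyrone acid 5, activated as chloride 8. This is the standard chromone construction, with the pyrone serving as an unusual aroyl unit. The enolate must attack the acid chloride and not the pyrone ring, and the ring closure must be run under acid mild enough for the 5-benzyl ether.

**5 from 4, 3, 2 and 1.** All six carbons of acid 5 come from galactaric acid 1. Its C1 becomes the lactone carbonyl, C2–O becomes the 3-oxygen (the future O4'), and C6 becomes the carboxyl that ends as chromone C2. Dehydration gives the acetoxypyrone salt 2. Benzylating the enolic hydroxyl alone requires a detour through methyl ester 3 and its benzyl ether 4. The ester cleavage must avoid free hydroxide, which would open the lactone.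

**7 from 6.** Two benzyl ethers are removed to reach 2',4',6'-trihydroxyacetophenone 6. The chelated ortho hydroxyl stays free in the forward direction.

**15 from 11 and 12.** The O–Si bond is cut to give lithium ethynolate 14 and silyl triflate 12. The C–O bond is cut to give lithium acetylide 13, made from acetylene 11. The forward sequence asks for oxygen transfer to an acetylide and O-silylation (not C-silylation) of the ynolate.

## Roads not taken

**Alternative 1:** Ring A would be cut at C7–C8 and C5–C6, with ring C kept as the preformed 4-pyranone ester A2. A2 already carries the differentiated catechol at the future C2, a methyl group (future C8) and an ester (future C5). In the forward step the methyl group is deprotonated to a vinylogous dienolate and acylated by A3, forming C7–C8. With excess lithium amide the new methyl ketone enolate closes onto the ring ester, forming C5–C6, and tautomerises to flavone A1.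
- Merits: two C–C bonds form in one flask, and the identity of O3' and O4' is bought with an aromatic starting material. In that respect this route is better than the chosen one, which must win the assignment in a cycloaddition.
- Weak points: A2 needs its own multi-step pyranone synthesis; A3 self-condenses under the excess base; the intermediate diketone can close through oxygen instead of carbon.
- Protecting groups: A1 emerges with free 5- and 7-hydroxyls. These must be benzylated (the chelated 5-hydroxyl sluggishly) and the methoxymethyl group removed before the route reaches phenol 18.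
- Comparison: the chosen plan delivers all four oxygens in their final protection state in the ring-forming step, from cheap feedstocks.

**Alternative 2:** Ring A would be cut at C4a–C5. The precursor is the 4-hydroxy-2-pyrone A5, which carries the aryl diketone side chain. A magnesium alkoxide opens the lactone to the polyketo ester, and chelation steers the C4a carbanion onto the ester carbonyl. This gives the phloroglucinol diketone A4, which cyclodehydrates to A1.
- Merits: the closure follows the polyketide logic of the natural ring A, needs no ring A protecting groups, and again leaves no doubt about ring B.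
- Weak points: A5 needs a stepwise polyketide assembly by dianion chemistry; aldol closure of the polyketo ester competes with the Claisen mode; the methoxymethyl ether must survive the acid cyclodehydration.
- Protecting groups: A1 again requires the reprotection described for alternative 1.
- Comparison: this road is longer and arrives in the wrong protection state. Its certainty about ring B is real. The chosen plan concentrates its uncertainty in one step and backs that step with a classical route to 18.

**Alternative 3:** Ring C would be cut at O1–C8a and C4–C4a. Fluoride releases an aryne from silyl triflate A8, and the aryne inserts into the carboxyl C–O bond of arylpropiolic acid A7 to give the o-hydroxyaryl ynone A6. A separate 6-endo oxa-Michael closure and removal of the methoxymethyl group would lead to 18.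
- Merits: the union is highly convergent. The benzyloxy group next to the aryne directs the carboxylate oxygen to the remote carbon, so the acyl group lands between the two oxygens as required. Ring A is already benzylated, so no reprotection follows. After the coupling this road is at least as short as the chosen one.
- Weak points: A8 needs several steps from a protected phloroglucinol; A7 is prone to decarboxylation under basic fluoride, and its alkyne can trap the aryne; A6 can close 5-exo to an aurone.
- Comparison: the chosen plan avoids the aryne precursor and uses commodity starting materials. It forms ring B and its oxygen pattern in the same operation, and it must accept a regiochemical question that alternative 3 does not have.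

Key step: step 9

Remark: the sulfate monoesters 19 and 20 are written as free hydrogen sulfates, as the target is drawn; in the flask they would be carried as sodium salts and the acid form released only at the end by cation exchange.

## Route

Step 1
Reactants: 1 galactaric acid
Product: 2 potassium 3-(acetyloxy)-2-oxo-2H-pyran-6-carboxylate
Conditions: Ac2O, KOAc, 100 °C; salt collected by filtration
Reagents that add atoms: acetic anhydride, CC(=O)OC(C)=O; potassium acetate, CC(=O)[O-].[K+]
Why: Peracetylation followed by acetate-induced β-eliminations of acetic acid and lactonisation of the resulting enol is the known dehydrative cyclisation of aldaric acids to 3-acyloxy-2-pyrone-6-carboxylates; all four stereocentres of 1 are destroyed.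

Step 2
Reactants: 2 potassium 3-(acetyloxy)-2-oxo-2H-pyran-6-carboxylate
Product: 3 methyl 3-hydroxy-2-oxo-2H-pyran-6-carboxylate
Conditions: HCl (from AcCl), MeOH, reflux
Reagents that add atoms: methanol, CO
Why: Acid-catalysed methanolysis of the enol acetate and Fischer esterification of the carboxyl group run together; the 2-pyrone lactone tolerates acid, whereas alkoxide would open it.

Step 3
Reactants: 3 methyl 3-hydroxy-2-oxo-2H-pyran-6-carboxylate
Product: 4 methyl 3-(benzyloxy)-2-oxo-2H-pyran-6-carboxylate
Conditions: BnBr, K2CO3, DMF, rt
Reagents that add atoms: benzyl bromide, BrCc1ccccc1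
Why: Williamson O-alkylation of the acidic enolic 3-hydroxyl; carbonate is too weak a nucleophile to open the lactone, and the ester blocks the carboxyl group.

Step 4
Reactants: 4 methyl 3-(benzyloxy)-2-oxo-2H-pyran-6-carboxylate
Product: 5 3-(benzyloxy)-2-oxo-2H-pyran-6-carboxylic acid
Conditions: Me3SnOH, ClCH2CH2Cl, 80 °C; then 1 M HCl wash
Reagents that add atoms: trimethyltin hydroxide, C[Sn](C)(C)O (supplies one carboxyl oxygen)
Why: Trimethyltin hydroxide cleaves unhindered methyl esters by tin-assisted acyl substitution without free hydroxide, so the pyrone lactone and the benzyl enol ether should stay intact.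

Step 5
Reactants: 6 2',4',6'-trihydroxyacetophenone
Product: 7 1-[2,4-bis(benzyloxy)-6-hydroxyphenyl]ethan-1-one
Conditions: BnBr (2.1 equiv), K2CO3, DMF, rt
Reagents that add atoms: benzyl bromide, BrCc1ccccc1
Why: Williamson etherification; the hydroxyl hydrogen-bonded to the acetyl carbonyl is the least nucleophilic and stays free, and the two ortho hydroxyls are equivalent, so no regiochemical question arises.

Step 6
Reactants: 5 3-(benzyloxy)-2-oxo-2H-pyran-6-carboxylic acid; 7 1-[2,4-bis(benzyloxy)-6-hydroxyphenyl]ethan-1-one
Product: 9 1-[2,4-bis(benzyloxy)-6-hydroxyphenyl]-3-[5-(benzyloxy)-6-oxo-6H-pyran-2-yl]propane-1,3-dione, via 3-(benzyloxy)-2-oxo-2H-pyran-6-carbonyl chloride 8 (not isolated)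
Conditions: 5, (COCl)2, DMF (cat.), CH2Cl2, 0 °C to rt, evaporate; 7, LiN(SiMe3)2 (3 equiv), THF, −78 °C, then 8, −78 to −20 °C; aq. NH4Cl
Reagents that add atoms: oxalyl chloride, ClC(=O)C(=O)Cl (its chlorine is in intermediate 8 only; no atom of it remains in 9)
Why: The acid is converted to its chloride, which C-acylates the lithium enolate of the dilithiated o-hydroxyacetophenone, the one-flask form of the Baker–Venkataraman synthesis of o-hydroxyaryl β-diketones; at −78 °C the acid chloride is far more electrophilic than any position of the pyrone ring.

Step 7
Reactants: 9 1-[2,4-bis(benzyloxy)-6-hydroxyphenyl]-3-[5-(benzyloxy)-6-oxo-6H-pyran-2-yl]propane-1,3-dione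
Product: 10 5,7-bis(benzyloxy)-2-[5-(benzyloxy)-6-oxo-6H-pyran-2-yl]-4H-chromen-4-one
Conditions: NaOAc, AcOH, 100 °C
Reagents that add atoms: none
Why: Cyclodehydration of the o-hydroxyaryl β-diketone (hemiketal formation, then loss of water) closes ring C; buffered acetic acid is mild enough to keep the 5-benzyl ether peri to the carbonyl.

Step 8
Reactants: 11 acetylene; 12 triisopropylsilyl trifluoromethanesulfonate
Product: 15 (ethynyloxy)tri(propan-2-yl)silane, via lithium acetylide 13 (not isolated), via lithium ethynolate 14 (not isolated)
Conditions: n-BuLi, THF, −78 °C; LiOOt-Bu (from t-BuOOH and LiN(SiMe3)2, THF, −78 °C), −78 to −10 °C; 12, −78 to 0 °C; pentane extraction, short-path distillation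
Reagents that add atoms: tert-butyl hydroperoxide, CC(C)(C)OO (supplies the ynol oxygen); n-butyllithium, [Li]CCCC (lithium of intermediates 13 and 14 only)
Why: Lithium tert-butyl peroxide transfers electrophilic oxygen to lithium acetylides to give ynolates, and the hard, hindered silyl triflate silylates the ynolate on oxygen; the sequence is established for 1-alkynes and is applied here to the parent acetylide, with the triisopropylsilyl group chosen for hydrolytic and thermal stability.

Step 9
Reactants: 10 5,7-bis(benzyloxy)-2-[5-(benzyloxy)-6-oxo-6H-pyran-2-yl]-4H-chromen-4-one; 15 (ethynyloxy)tri(propan-2-yl)silane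
Product: 17 5,7-bis(benzyloxy)-2-{4-(benzyloxy)-3-[(triisopropylsilyl)oxy]phenyl}-4H-chromen-4-one, via bridged lactone cycloadduct 16 (not isolated)
Conditions: 15 (3 equiv), PhMe, 110 °C, sealed tube (−CO2)
Reagents that add atoms: none
Why: Proposed new method: the electron-rich alkyne 15 and the 2-pyrone of 10 should combine in an inverse-demand Diels–Alder reaction, an asynchronous [4+2] closure in which the unsubstituted, nucleophilic alkyne carbon leads the bonding to pyrone C6 (δ to the lactone carbonyl, bearing the ring oxygen, the position at which nucleophiles enter 2-pyrones) and the silyloxy-bearing carbon, which takes on oxocarbenium character, closes onto C3; the closest known reaction type is the cycloaddition of electron-poor 2-pyrones with alkoxyalkynes, ynamines or ketene acetals followed by loss of CO2. The bridged lactone 16 then loses CO2 by retro-[4+2] cycloreversion, so ring B, the one ring closed, is formed by intermolecular [4+2] cycloaddition and appears aromatic without an oxidant. No stereocentre is set: the two bridgeheads of 16 are racemic and vanish with the CO2. The selectivity needed is regiochemical (silyloxy at C3', benzyloxy at C4'); it rests on the polarisation of the ynol ether, on the intrinsic electrophilicity of pyrone C6 and on the bulk of the triisopropylsilyloxy group, which avoids the carbon that carries the chromone. The chromone C2–C3 bond is a fully substituted vinylogous ester and a poor 2π partner, so it should not compete. Excess 15 and heating in a closed vessel are meant to compensate for the benzyloxy donor, which raises the pyrone LUMO.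

Step 10
Reactants: 17 5,7-bis(benzyloxy)-2-{4-(benzyloxy)-3-[(triisopropylsilyl)oxy]phenyl}-4H-chromen-4-one
Product: 18 5,7-bis(benzyloxy)-2-[4-(benzyloxy)-3-hydroxyphenyl]-4H-chromen-4-one
Conditions: n-Bu4NF, AcOH, THF, 0 °C
Reagents that add atoms: none
Why: Fluoride cleaves the aryl silyl ether through the strong Si–F bond; benzyl ethers and the chromone are inert, and the acetic acid buffer keeps the medium from becoming strongly basic.

Step 11
Reactants: 18 5,7-bis(benzyloxy)-2-[4-(benzyloxy)-3-hydroxyphenyl]-4H-chromen-4-one
Product: 19 2-(benzyloxy)-5-[5,7-bis(benzyloxy)-4-oxo-4H-chromen-2-yl]phenyl hydrogen sulfate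
Conditions: SO3·pyridine, pyridine, 50 °C; aq. NaHCO3 work-up (sodium salt)
Reagents that add atoms: sulfur trioxide–pyridine complex, O=S(=O)([O-])[n+]1ccccc1
Why: O-sulfonation of a phenol by the sulfur trioxide–pyridine complex; the 3'-hydroxyl is the only free hydroxyl, so the position of the sulfate is fixed by the protecting group pattern.

Step 12
Reactants: 19 2-(benzyloxy)-5-[5,7-bis(benzyloxy)-4-oxo-4H-chromen-2-yl]phenyl hydrogen sulfate
Product: 20 luteolin 3'-sulfate [5-(5,7-dihydroxy-4-oxo-4H-chromen-2-yl)-2-hydroxyphenyl hydrogen sulfate]
Conditions: H2 (1 atm), 10% Pd/C, MeOH–THF, rt; then cation-exchange resin (H+ form), 0 °C, freeze-drying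
Reagents that add atoms: none
Why: Catalytic hydrogenolysis removes the three aryl benzyl ethers under neutral conditions in which the aryl sulfate anion is inert; the conjugated chromone double bond is reduced much more slowly than benzyl ethers are cleaved.

## Compound list

1 | galactaric acid (mucic acid, meso) | OC(=O)[C@H](O)[C@@H](O)[C@@H](O)[C@H](O)C(=O)O | starting material
2 | potassium 3-(acetyloxy)-2-oxo-2H-pyran-6-carboxylate | CC(=O)Oc1ccc(C(=O)[O-])oc1=O.[K+] | intermediate
3 | methyl 3-hydroxy-2-oxo-2H-pyran-6-carboxylate | COC(=O)c1ccc(O)c(=O)o1 | intermediate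
4 | methyl 3-(benzyloxy)-2-oxo-2H-pyran-6-carboxylate | COC(=O)c1ccc(OCc2ccccc2)c(=O)o1 | intermediate
5 | 3-(benzyloxy)-2-oxo-2H-pyran-6-carboxylic acid | OC(=O)c1ccc(OCc2ccccc2)c(=O)o1 | intermediate
6 | 2',4',6'-trihydroxyacetophenone | CC(=O)c1c(O)cc(O)cc1O | starting material
7 | 1-[2,4-bis(benzyloxy)-6-hydroxyphenyl]ethan-1-one | CC(=O)c1c(O)cc(OCc2ccccc2)cc1OCc1ccccc1 | intermediate
8 | 3-(benzyloxy)-2-oxo-2H-pyran-6-carbonyl chloride | ClC(=O)c1ccc(OCc2ccccc2)c(=O)o1 | intermediate
9 | 1-[2,4-bis(benzyloxy)-6-hydroxyphenyl]-3-[5-(benzyloxy)-6-oxo-6H-pyran-2-yl]propane-1,3-dione (drawn as the diketo tautomer) | O=C(CC(=O)c1ccc(OCc2ccccc2)c(=O)o1)c1c(O)cc(OCc2ccccc2)cc1OCc1ccccc1 | intermediate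
10 | 5,7-bis(benzyloxy)-2-[5-(benzyloxy)-6-oxo-6H-pyran-2-yl]-4H-chromen-4-one | O=c1oc(-c2cc(=O)c3c(OCc4ccccc4)cc(OCc4ccccc4)cc3o2)ccc1OCc1ccccc1 | intermediate
11 | acetylene (ethyne) | C#C | starting material
12 | triisopropylsilyl trifluoromethanesulfonate | CC(C)[Si](C(C)C)(C(C)C)OS(=O)(=O)C(F)(F)F | starting material
13 | lithium acetylide | [Li]C#C | intermediate
14 | lithium ethynolate | [Li+].[O-]C#C | intermediate
15 | (ethynyloxy)tri(propan-2-yl)silane | C#CO[Si](C(C)C)(C(C)C)C(C)C | intermediate
16 | 4-(benzyloxy)-1-[5,7-bis(benzyloxy)-4-oxo-4H-chromen-2-yl]-5-[(triisopropylsilyl)oxy]-2-oxabicyclo[2.2.2]octa-5,7-dien-3-one (racemic, one enantiomer drawn; the bridgeheads can only be joined in this relative sense) | O=C1O[C@@]2(c3cc(=O)c4c(OCc5ccccc5)cc(OCc5ccccc5)cc4o3)C=C[C@]1(OCc1ccccc1)C(O[Si](C(C)C)(C(C)C)C(C)C)=C2 | intermediate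
17 | 5,7-bis(benzyloxy)-2-{4-(benzyloxy)-3-[(triisopropylsilyl)oxy]phenyl}-4H-chromen-4-one | O=c1cc(-c2ccc(OCc3ccccc3)c(O[Si](C(C)C)(C(C)C)C(C)C)c2)oc2cc(OCc3ccccc3)cc(OCc3ccccc3)c12 | intermediate
18 | 5,7-bis(benzyloxy)-2-[4-(benzyloxy)-3-hydroxyphenyl]-4H-chromen-4-one | O=c1cc(-c2ccc(OCc3ccccc3)c(O)c2)oc2cc(OCc3ccccc3)cc(OCc3ccccc3)c12 | intermediate
19 | 2-(benzyloxy)-5-[5,7-bis(benzyloxy)-4-oxo-4H-chromen-2-yl]phenyl hydrogen sulfate | O=c1cc(-c2ccc(OCc3ccccc3)c(OS(=O)(=O)O)c2)oc2cc(OCc3ccccc3)cc(OCc3ccccc3)c12 | intermediate
20 | luteolin 3'-sulfate | O=c1cc(-c2ccc(O)c(OS(=O)(=O)O)c2)oc2cc(O)cc(O)c12 | target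

## Step count and least certain steps

Total: 12 steps. Longest linear sequence: 10 steps (steps 1–4, 6, 7, 9–12).

**Step 9 (key step).** Two things can go wrong. The orientation may be lost or reversed, because the chromone draws electron density through the diene towards pyrone C3 and the benzyloxy donor weakens the electrophilicity of C6; this would put the silyloxy group at C2'. Alternatively the cycloaddition may be too slow, so that thermal isomerisation of 15 to the silylketene, or its oligomerisation, outruns it. The fallback uses known chemistry only and sets out from acetophenone 7. Claisen–Schmidt condensation of 7 with commercial 4-(benzyloxy)-3-hydroxybenzaldehyde F1 (KOH, EtOH) should give the chalcone (E)-1-[2,4-bis(benzyloxy)-6-hydroxyphenyl]-3-[4-(benzyloxy)-3-hydroxyphenyl]prop-2-en-1-one F2. Oxidative cyclisation of F2 with catalytic I2 in DMSO at 120 °C should give phenol 18, where the route is rejoined.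

**Step 8.** Monolithium acetylide may disproportionate on warming before it is oxidised. The unhindered ynolate carbon may be silylated instead of oxygen, giving the silylketene. The small, volatile product may be lost on isolation. The fallback delivers the same two carbons at the ketene acetal oxidation level and sets out from pyronylchromone 10. Heating 10 with 1,1-bis[(trimethylsilyl)oxy]ethene F3 (from trimethylsilyl acetate, LiN(i-Pr)2 and Me3SiCl) should give cycloaddition, loss of CO2 and elimination of trimethylsilanol. The product would be 5,7-bis(benzyloxy)-2-{4-(benzyloxy)-3-[(trimethylsilyl)oxy]phenyl}-4H-chromen-4-one F4, which is hydrolysed on mildly acidic work-up to phenol 18.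

**Step 4.** The tin hydroxide may open the pyrone lactone in competition with the ester cleavage. The fallback avoids the free acid and sets out from methyl ester 4. A crossed Claisen condensation of 4 with the dilithium dianion of 7 (LiN(SiMe3)2, THF, −78 °C) should give diketone 9 directly, with no new isolated compound.

**Step 6.** The enolate may add to the pyrone ring (conjugate addition or attack at the lactone carbonyl), or acylation may occur on the phenoxide oxygen or twice. The fallback separates the two events and sets out from acid 5 and acetophenone 7. Carbodiimide esterification (EDC·HCl, DMAP, CH2Cl2) should give 2-acetyl-3,5-bis(benzyloxy)phenyl 3-(benzyloxy)-2-oxo-2H-pyran-6-carboxylate F5. Intramolecular acyl transfer with KOt-Bu in THF at 0 °C (Baker–Venkataraman rearrangement) should then give diketone 9.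

**Step 12.** The C2–C3 double bond may be partly saturated, the 5-benzyl ether may cleave incompletely, or the sulfate may be lost once the free acid forms. The fallback keeps the sulfate masked until the end and sets out from phenol 18. 2,2,2-Trichloroethyl chlorosulfate with Et3N and DMAP should give 2-(benzyloxy)-5-[5,7-bis(benzyloxy)-4-oxo-4H-chromen-2-yl]phenyl 2,2,2-trichloroethyl sulfate F6. BCl3 with pentamethylbenzene in CH2Cl2 at −78 °C should remove the benzyl ethers and give 5-(5,7-dihydroxy-4-oxo-4H-chromen-2-yl)-2-hydroxyphenyl 2,2,2-trichloroethyl sulfate F7. Zinc dust with HCO2NH4 in MeOH should then release the sulfate and give 20.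

## Further compounds

F1 | step 9 | 4-(benzyloxy)-3-hydroxybenzaldehyde | O=Cc1ccc(OCc2ccccc2)c(O)c1
F2 | step 9 | (E)-1-[2,4-bis(benzyloxy)-6-hydroxyphenyl]-3-[4-(benzyloxy)-3-hydroxyphenyl]prop-2-en-1-one | O=C(/C=C/c1ccc(OCc2ccccc2)c(O)c1)c1c(O)cc(OCc2ccccc2)cc1OCc1ccccc1
F3 | step 8 | 1,1-bis[(trimethylsilyl)oxy]ethene | C=C(O[Si](C)(C)C)O[Si](C)(C)C
F4 | step 8 | 5,7-bis(benzyloxy)-2-{4-(benzyloxy)-3-[(trimethylsilyl)oxy]phenyl}-4H-chromen-4-one | O=c1cc(-c2ccc(OCc3ccccc3)c(O[Si](C)(C)C)c2)oc2cc(OCc3ccccc3)cc(OCc3ccccc3)c12
F0 | step 4 | none | none
F5 | step 6 | 2-acetyl-3,5-bis(benzyloxy)phenyl 3-(benzyloxy)-2-oxo-2H-pyran-6-carboxylate | CC(=O)c1c(OC(=O)c2ccc(OCc3ccccc3)c(=O)o2)cc(OCc2ccccc2)cc1OCc1ccccc1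
F6 | step 12 | 2-(benzyloxy)-5-[5,7-bis(benzyloxy)-4-oxo-4H-chromen-2-yl]phenyl 2,2,2-trichloroethyl sulfate | O=c1cc(-c2ccc(OCc3ccccc3)c(OS(=O)(=O)OCC(Cl)(Cl)Cl)c2)oc2cc(OCc3ccccc3)cc(OCc3ccccc3)c12
F7 | step 12 | 5-(5,7-dihydroxy-4-oxo-4H-chromen-2-yl)-2-hydroxyphenyl 2,2,2-trichloroethyl sulfate | O=c1cc(-c2ccc(O)c(OS(=O)(=O)OCC(Cl)(Cl)Cl)c2)oc2cc(O)cc(O)c12
A1 | alternative 1 | 2-[4-(benzyloxy)-3-(methoxymethoxy)phenyl]-5,7-dihydroxy-4H-chromen-4-one | O=c1cc(-c2ccc(OCc3ccccc3)c(OCOC)c2)oc2cc(O)cc(O)c12
A2 | alternative 1 | ethyl 6-[4-(benzyloxy)-3-(methoxymethoxy)phenyl]-2-methyl-4-oxo-4H-pyran-3-carboxylate | CCOC(=O)c1c(C)oc(-c2ccc(OCc3ccccc3)c(OCOC)c2)cc1=O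
A3 | alternative 1 | ethyl acetate | CCOC(C)=O
A4 | alternative 2 | 1-[4-(benzyloxy)-3-(methoxymethoxy)phenyl]-3-(2,4,6-trihydroxyphenyl)propane-1,3-dione | O=C(CC(=O)c1ccc(OCc2ccccc2)c(OCOC)c1)c1c(O)cc(O)cc1O
A5 | alternative 2 | 6-{4-[4-(benzyloxy)-3-(methoxymethoxy)phenyl]-2,4-dioxobutyl}-4-hydroxy-2H-pyran-2-one | O=C(CC(=O)Cc1cc(O)cc(=O)o1)c1ccc(OCc2ccccc2)c(OCOC)c1
A6 | alternative 3 | 1-[2,4-bis(benzyloxy)-6-hydroxyphenyl]-3-[4-(benzyloxy)-3-(methoxymethoxy)phenyl]prop-2-yn-1-one | O=C(C#Cc1ccc(OCc2ccccc2)c(OCOC)c1)c1c(O)cc(OCc2ccccc2)cc1OCc1ccccc1
A7 | alternative 3 | 3-[4-(benzyloxy)-3-(methoxymethoxy)phenyl]prop-2-ynoic acid | OC(=O)C#Cc1ccc(OCc2ccccc2)c(OCOC)c1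
A8 | alternative 3 | 3,5-bis(benzyloxy)-2-(trimethylsilyl)phenyl trifluoromethanesulfonate | C[Si](C)(C)c1c(OCc2ccccc2)cc(OCc2ccccc2)cc1OS(=O)(=O)C(F)(F)F
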